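**Retrosynthetic overview**

1. The aldehyde, acid and acetate are unmasked last. The (E)-C13=C14 acid with its C16 oxygen comes from a [2,3]-selenoxide shift of a 3-methylene ester chain (C13=C16), and the C6=C7 alkene from syn-dehydration of a C7 carbinol.
2. Key disconnection C11–C12 (together with C8–C17): the C7 ketone carrying the whole side chain and the 8-CH2OH is made from a tricyclic cyclopropyl ketone, a side-chain allylstannane and formaldehyde (stannyl-ketyl ring opening, allyl transfer, tin-enolate aldol).
3. Enabling feature: C11 sits on C9, C9 is bonded to C8, and C8 is flanked by C7, an sp2 carbon of ring B. With C7 as a temporary carbonyl, C8–C9–C11 can be closed to a cyclopropane fused to ring B. A C7 ketyl cleaves its C8–C11 bond (not in the target), which makes C11 a radical and C8 an enolate carbon.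
4. The cyclopropyl ketone comes from an OH-directed Simmons–Smith reaction on the 7α-ol of the 8-en-7-one, this from the trans-decalone, and this from a Robinson enone built from 2,2,6-trimethylcyclohexanone and methyl vinyl ketone (chiral-imine Michael addition sets C10).
5. Ring order: ring A is the starting ketone; ring B is closed by Michael/aldol annulation; the cyclopropane (temporary third ring) is made next and opened in the key step.

Key step: step 13

Remarks: labdane numbering is used for skeleton atoms; α is the face of the decalin that carries the C10 methyl group, β the opposite face (target: 5β-H, 9β-H with C11 α, 8α-H with C17 β). The (R)-amine is taken to induce the S configuration at the quaternary carbon, the usual sense of chiral-imine Michael additions; the (S)-amine would give the enantiomeric series. Monomeric formaldehyde is generated separately by cracking paraformaldehyde.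

**Route**

Step 1
Reactants: 1 2,2,6-trimethylcyclohexanone (racemic); 2 (R)-1-phenylethylamine
Product: 3 (R)-N-(2,2,6-trimethylcyclohexylidene)-1-phenylethanamine
Conditions: cat. TsOH, toluene, reflux, Dean–Stark
Reagents that add atoms: none
Why: Acid-catalysed ketimine condensation with azeotropic removal of water; the stereocentre of racemic 1 does not matter because it is planarised in the next step.

Step 2
Reactants: 3 imine; 4 methyl vinyl ketone
Product: 6 (S)-2,2,6-trimethyl-6-(3-oxobutyl)cyclohexanone, via Michael-adduct imine 5 (not isolated)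
Conditions: THF, 40 °C; then 10% aq. AcOH, rt
Reagents that add atoms: water, O
Why: Chiral-imine Michael addition through the secondary enamine (which can form only towards C6 because C2 is quaternary): the aza-ene-like transition state delivers the enone to the enamine face anti to the phenyl group, so the (R)-auxiliary should set the quaternary centre (future C10) as S, and aqueous acid then hydrolyses the imine.

Step 3
Reactants: 6 diketone
Product: 7 (4aS)-4a,8,8-trimethyl-4,4a,5,6,7,8-hexahydronaphthalen-2(3H)-one (labdane numbering: 4,4,10-trimethyl-5-en-7-one)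
Conditions: KOH (0.3 equiv), EtOH, reflux
Reagents that add atoms: none
Why: Intramolecular aldol condensation (second stage of a Robinson annulation) closes ring B by attack of the methyl-ketone enolate on the ring carbonyl and dehydration to the conjugated enone.

Step 4
Reactants: 7 enone
Product: 8 trans-fused 4,4,10-trimethyldecalin-7-one (5β-H, 10α-Me)
Conditions: Li, NH3(l)/THF, t-BuOH (1 equiv), −78 °C; then NH4Cl
Reagents that add atoms: none
Why: Birch-type dissolving-metal conjugate reduction; protonation of the β-carbanion at C5 on the axial face anti to the angular methyl should give the trans ring fusion, as with steroidal 4-en-3-ones.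

Step 5
Reactants: 8 trans-decalone
Product: 9 trans-fused 4,4,10-trimethyloctal-8-en-7-one (C8=C9 conjugated to C7=O)
Conditions: IBX, DMSO/toluene, 70 °C
Reagents that add atoms: none
Why: IBX dehydrogenation through the enol; the trans-decalone enolises towards C8 (as 5α-3-keto steroids give 1-en-3-ones) and C6 is shielded by the C4 gem-dimethyl group.

Step 6
Reactants: 9 enone
Product: 10 7α-hydroxy-4,4,10-trimethyloctal-8-ene (allylic alcohol, OH on the face of the C10 methyl)
Conditions: NaBH4, CeCl3·7H2O, MeOH, −78 °C
Reagents that add atoms: none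
Why: Luche 1,2-reduction; axial hydride delivery from the β face should give the pseudo-equatorial 7α-alcohol.

Step 7
Reactants: 10 allylic alcohol
Product: 11 tricyclic cyclopropyl carbinol (CH2 = C11 bridging C8 and C9 on the α face, 7α-OH)
Conditions: Et2Zn, CH2I2, CH2Cl2, 0 °C to rt
Reagents that add atoms: diiodomethane, ICI
Why: Hydroxyl-directed Simmons–Smith cyclopropanation (Furukawa conditions): the zinc alkoxide delivers CH2 to the α face syn to the 7α-OH, overriding the steric bias of the angular methyl, and so fixes C9 with C11 α.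

Step 8
Reactants: 11 cyclopropyl carbinol
Product: 12 tricyclic cyclopropyl ketone (C8–C9–C11 ring on the α face, C7 ketone)
Conditions: Dess–Martin periodinane, pyridine, CH2Cl2, 0 °C to rt
Reagents that add atoms: none
Why: Dess–Martin oxidation under buffered, non-acidic conditions that leave the cyclopropane intact.

Step 9
Reactants: 13 itaconic anhydride; 14 2-(trimethylsilyl)ethanol
Product: 15 4-[2-(trimethylsilyl)ethyl] hydrogen 2-methylenesuccinate
Conditions: toluene, 80 °C
Reagents that add atoms: none
Why: Ring-opening alcoholysis of the anhydride at the non-conjugated, more electrophilic carbonyl gives the 4-monoester with the free acrylic acid.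

Step 10
Reactants: 15 half ester
Product: 17 2-(trimethylsilyl)ethyl 3-(hydroxymethyl)but-3-enoate, via mixed carbonic anhydride 16 (not isolated)
Conditions: i-BuOCOCl, N-methylmorpholine, THF, −15 °C; then NaBH4, H2O, 0 °C
Reagents that add atoms: none
Why: Chemoselective reduction of the carboxylic acid through its mixed carbonic anhydride with NaBH4 (1,2-reduction to the allylic alcohol; the ester is not touched).

Step 11
Reactants: 17 allylic alcohol
Product: 18 2-(trimethylsilyl)ethyl 3-(bromomethyl)but-3-enoate
Conditions: CBr4, PPh3, CH2Cl2, 0 °C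
Reagents that add atoms: carbon tetrabromide, BrC(Br)(Br)Br
Why: Appel bromination of the primary allylic alcohol under neutral conditions.

Step 12
Reactants: 18 allylic bromide
Product: 19 2-(trimethylsilyl)ethyl 3-[(tributylstannyl)methyl]but-3-enoate
Conditions: Bu3SnH, LDA, THF, 0 °C; then 18, −78 °C
Reagents that add atoms: tributyltin hydride, CCCC[SnH](CCCC)CCCC
Why: Displacement of the allylic bromide by tributylstannyllithium; SN2 and SN2′ attack give the same product because the two allyl termini are equivalent.

Step 13
Reactants: 12 tricyclic cyclopropyl ketone; 19 allylstannane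
Product: 22 2-(trimethylsilyl)ethyl 5-[8β-(hydroxymethyl)-4,4,10-trimethyl-7-oxo-trans-decalin-9α-yl]-3-methylenepentanoate, via tributyltin enolate 20 (not isolated), via tributylstannyl aldolate 21 (not isolated)
Conditions: 19 (2.5 equiv), AIBN (0.3 equiv, in portions), PhH, 80 °C; then CH2O (gas), THF, −40 to 0 °C; pH 7 buffer
Reagents that add atoms: formaldehyde, C=O
Why: Bu3Sn• (chain carrier, started by AIBN) adds to the C7 carbonyl oxygen of 12, and the O-stannyl ketyl opens the cyclopropane by β-scission of the exocyclic C8–C11 bond (the bond best aligned with the ketyl SOMO) to give the tin enolate of the C7 ketone and a primary radical at C11, which adds to the CH2= terminus of 19 and expels Bu3Sn•, forming C11–C12. The closest known reaction type is the O-stannyl-ketyl fragmentation of α-ketocyclopropanes with radical allyl transfer from an allylstannane (Keck allylation), followed by aldol addition of the tributyltin enolate so formed. No ring is closed: the temporary three-membered ring is opened, and ring B stays six-membered because scission of the ring-fusion bond C8–C9 (ring enlargement) is stereoelectronically disfavoured and the primary radical is trapped by excess 19 before it can equilibrate. C9 keeps the configuration fixed in step 7 (C11 α); the new stereocentre C8 is set in the aldol step, where formaldehyde attacks the Δ7 tin enolate from the β face, anti to the axial C10 methyl group and trans to the new C9 chain, giving the diequatorial 8β-hydroxymethyl ketone, which is also the thermodynamic epimer. The selectivities needed are C11 over C9 radical formation (secured by the orbital alignment in the fused bicyclo[4.1.0]heptan-2-one), allyl transfer over hydrogen abstraction (no tin hydride is present) and C8 over C6 aldol addition (the enolate is formed regiospecifically and is not equilibrated). In one operation the step joins the two fragments, installs C17 and sets C8.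

Step 14
Reactants: 22 β-hydroxy ketone
Product: 23 17-O-tert-butyldimethylsilyl ether of 22
Conditions: TBSCl, imidazole, DMF, 0 °C to rt
Reagents that add atoms: tert-butyldimethylsilyl chloride, CC(C)(C)[Si](C)(C)Cl
Why: Silylation of the primary alcohol protects C17–OH through the reduction, dehydration and enolate steps.

Step 15
Reactants: 23 ketone
Product: 24 7β-alcohol of 23 (axial OH, cis to the C8 substituent)
Conditions: L-Selectride, THF, −78 °C; then H2O
Reagents that add atoms: none
Why: L-Selectride reduction; the bulky hydride attacks the C7 ketone equatorially and should give the axial 7β-alcohol, trans to 8α-H.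

Step 16
Reactants: 24 7β-alcohol
Product: 25 2-(trimethylsilyl)ethyl 5-[8β-(tert-butyldimethylsilyloxymethyl)-4,4,10-trimethyl-trans-octal-6-en-9α-yl]-3-methylenepentanoate
Conditions: Burgess reagent, PhH, 50 °C
Reagents that add atoms: none
Why: Burgess dehydration, a syn (Ei) elimination: the 7β-sulfamate has a cis hydrogen only at C6 (6β-H) because the only hydrogen on C8 is α, so the C6=C7 alkene should form regiospecifically.

Step 17
Reactants: 25 β,γ-unsaturated ester
Product: 26 2-(phenylselanyl) derivative of 25 (selenium on C14, both epimers)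
Conditions: LDA, THF, −78 °C; then PhSeBr
Reagents that add atoms: phenylselenyl bromide, Br[Se]c1ccccc1
Why: α-Selenenylation of the ester dienolate (kinetic attack at the α-carbon C14) places the selenide next to the 1,1-disubstituted alkene.

Step 18
Reactants: 26 α-seleno ester
Product: 29 2-(trimethylsilyl)ethyl (E)-3-(hydroxymethyl)-5-[8β-(tert-butyldimethylsilyloxymethyl)-4,4,10-trimethyl-trans-octal-6-en-9α-yl]pent-2-enoate, via allyl selenoxide 27 (not isolated), via allyl selenenate 28 (not isolated)
Conditions: 30% H2O2, pyridine, CH2Cl2, 0 °C to rt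
Reagents that add atoms: hydrogen peroxide, OO
Why: Oxidation to the allyl selenoxide triggers a [2,3]-sigmatropic (selenoxide–selenenate) rearrangement that moves oxygen to C16 and the alkene to C13=C14; the ester on the selenium-bearing carbon takes the pseudo-equatorial position in the envelope transition state, so CO2R should end trans to CH2O (E), as in the [2,3] step of SeO2 allylic oxidations, and the selenenate is cleaved in situ.

Step 19
Reactants: 29 allylic alcohol
Product: 30 16-O-acetate of 29
Conditions: Ac2O, pyridine, cat. DMAP, CH2Cl2, 0 °C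
Reagents that add atoms: acetic anhydride, CC(=O)OC(C)=O
Why: DMAP-catalysed acetylation of the primary allylic alcohol.

Step 20
Reactants: 30 acetate
Product: 31 (E)-3-(acetoxymethyl)-5-[8β-(hydroxymethyl)-4,4,10-trimethyl-trans-octal-6-en-9α-yl]pent-2-enoic acid
Conditions: TBAF, AcOH, THF, 0 °C to rt
Reagents that add atoms: none
Why: Fluoride-induced cleavage of both silicon groups in one operation (TBS ether by Si–O cleavage, 2-(trimethylsilyl)ethyl ester by β-elimination), buffered with acetic acid so that the acetate survives.

Step 21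
Reactants: 31 hydroxy acid
Product: 32 target, (E)-3-(acetoxymethyl)-5-[8β-formyl-4,4,10-trimethyl-trans-octal-6-en-9α-yl]pent-2-enoic acid
Conditions: Dess–Martin periodinane, CH2Cl2, 0 °C; Na2S2O3/pH 7 buffer
Reagents that add atoms: none
Why: Dess–Martin oxidation of the homoallylic primary alcohol to the β,γ-unsaturated aldehyde under neutral conditions that tolerate the free acid and avoid epimerisation at C8 (already the equatorial, more stable epimer) and migration of the C6=C7 alkene into conjugation.

**Compound list**

1 | 2,2,6-trimethylcyclohexanone (racemic) | CC1CCCC(C)(C)C1=O | starting material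
2 | (R)-1-phenylethylamine | C[C@@H](N)c1ccccc1 | starting material
3 | (R)-N-(2,2,6-trimethylcyclohexylidene)-1-phenylethanamine (C6 epimers) | CC1CCCC(C)(C)C1=N[C@H](C)c1ccccc1 | intermediate
4 | methyl vinyl ketone | CC(=O)C=C | starting material
5 | (R)-1-phenylethyl imine of 6 (Michael adduct, quaternary centre S) | CC(=O)CC[C@]1(C)CCCC(C)(C)C1=N[C@H](C)c1ccccc1 | intermediate (not isolated)
6 | (S)-2,2,6-trimethyl-6-(3-oxobutyl)cyclohexanone | CC(=O)CC[C@]1(C)CCCC(C)(C)C1=O | intermediate
7 | (4aS)-4a,8,8-trimethyl-4,4a,5,6,7,8-hexahydronaphthalen-2(3H)-one | C1CC(=O)C=C2C(C)(C)CCC[C@@]12C | intermediate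
8 | trans-fused 4,4,10-trimethyldecalin-7-one (5β-H, 10α-Me) | C1CC(=O)C[C@@H]2C(C)(C)CCC[C@@]12C | intermediate
9 | trans-fused 4,4,10-trimethyloctal-8-en-7-one | C1=CC(=O)C[C@@H]2C(C)(C)CCC[C@@]12C | intermediate
10 | 7α-hydroxy-4,4,10-trimethyloctal-8-ene (trans-fused) | C1=C[C@H](O)C[C@@H]2C(C)(C)CCC[C@@]12C | intermediate
11 | tricyclic cyclopropyl carbinol (C11 bridging C8 and C9 on the α face, 7α-OH) | [C@H]14C[C@@H]4[C@H](O)C[C@@H]2C(C)(C)CCC[C@@]12C | intermediate
12 | tricyclic cyclopropyl ketone (C8–C9–C11 ring on the α face, C7 ketone) | [C@H]14C[C@@H]4C(=O)C[C@@H]2C(C)(C)CCC[C@@]12C | intermediate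
13 | itaconic anhydride | C=C1CC(=O)OC1=O | starting material
14 | 2-(trimethylsilyl)ethanol | C[Si](C)(C)CCO | starting material
15 | 4-[2-(trimethylsilyl)ethyl] hydrogen 2-methylenesuccinate | C=C(CC(=O)OCC[Si](C)(C)C)C(=O)O | intermediate
16 | mixed isobutyl carbonic anhydride of 15 | C=C(CC(=O)OCC[Si](C)(C)C)C(=O)OC(=O)OCC(C)C | intermediate (not isolated)
17 | 2-(trimethylsilyl)ethyl 3-(hydroxymethyl)but-3-enoate | C=C(CO)CC(=O)OCC[Si](C)(C)C | intermediate
18 | 2-(trimethylsilyl)ethyl 3-(bromomethyl)but-3-enoate | C=C(CBr)CC(=O)OCC[Si](C)(C)C | intermediate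
19 | 2-(trimethylsilyl)ethyl 3-[(tributylstannyl)methyl]but-3-enoate | C=C(C[Sn](CCCC)(CCCC)CCCC)CC(=O)OCC[Si](C)(C)C | intermediate
20 | tributyltin enolate (C7–O–Sn, C7=C8) of the ring-opened, allylated ketone | C=C(CC(=O)OCC[Si](C)(C)C)CC[C@@H]1C=C(O[Sn](CCCC)(CCCC)CCCC)C[C@@H]2C(C)(C)CCC[C@@]12C | intermediate (not isolated)
21 | tributylstannyl aldolate (17-O-SnBu3 derivative of 22) | C=C(CC(=O)OCC[Si](C)(C)C)CC[C@@H]1[C@@H](CO[Sn](CCCC)(CCCC)CCCC)C(=O)C[C@@H]2C(C)(C)CCC[C@@]12C | intermediate (not isolated)
22 | 2-(trimethylsilyl)ethyl 5-[8β-(hydroxymethyl)-4,4,10-trimethyl-7-oxo-trans-decalin-9α-yl]-3-methylenepentanoate | C=C(CC(=O)OCC[Si](C)(C)C)CC[C@@H]1[C@@H](CO)C(=O)C[C@@H]2C(C)(C)CCC[C@@]12C | intermediate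
23 | 17-O-TBS ether of 22 | C=C(CC(=O)OCC[Si](C)(C)C)CC[C@@H]1[C@@H](CO[Si](C)(C)C(C)(C)C)C(=O)C[C@@H]2C(C)(C)CCC[C@@]12C | intermediate
24 | 7β-alcohol of 23 | C=C(CC(=O)OCC[Si](C)(C)C)CC[C@@H]1[C@@H](CO[Si](C)(C)C(C)(C)C)[C@@H](O)C[C@@H]2C(C)(C)CCC[C@@]12C | intermediate
25 | Δ6-alkene: 2-(trimethylsilyl)ethyl 5-[8β-(TBS-oxymethyl)-4,4,10-trimethyl-trans-octal-6-en-9α-yl]-3-methylenepentanoate | C=C(CC(=O)OCC[Si](C)(C)C)CC[C@@H]1[C@@H](CO[Si](C)(C)C(C)(C)C)C=C[C@@H]2C(C)(C)CCC[C@@]12C | intermediate
26 | 2-(phenylselanyl) derivative of 25 (C14 epimers) | C=C(C([Se]c3ccccc3)C(=O)OCC[Si](C)(C)C)CC[C@@H]1[C@@H](CO[Si](C)(C)C(C)(C)C)C=C[C@@H]2C(C)(C)CCC[C@@]12C | intermediate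
27 | selenoxide of 26 | C=C(C([Se](=O)c3ccccc3)C(=O)OCC[Si](C)(C)C)CC[C@@H]1[C@@H](CO[Si](C)(C)C(C)(C)C)C=C[C@@H]2C(C)(C)CCC[C@@]12C | intermediate (not isolated)
28 | (E)-allyl selenenate (C16–O–SePh) | O([Se]c3ccccc3)C/C(=C/C(=O)OCC[Si](C)(C)C)CC[C@@H]1[C@@H](CO[Si](C)(C)C(C)(C)C)C=C[C@@H]2C(C)(C)CCC[C@@]12C | intermediate (not isolated)
29 | 2-(trimethylsilyl)ethyl (E)-3-(hydroxymethyl)-5-[8β-(TBS-oxymethyl)-4,4,10-trimethyl-trans-octal-6-en-9α-yl]pent-2-enoate | OC/C(=C/C(=O)OCC[Si](C)(C)C)CC[C@@H]1[C@@H](CO[Si](C)(C)C(C)(C)C)C=C[C@@H]2C(C)(C)CCC[C@@]12C | intermediate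
30 | 16-O-acetate of 29 | CC(=O)OC/C(=C/C(=O)OCC[Si](C)(C)C)CC[C@@H]1[C@@H](CO[Si](C)(C)C(C)(C)C)C=C[C@@H]2C(C)(C)CCC[C@@]12C | intermediate
31 | (E)-3-(acetoxymethyl)-5-[8β-(hydroxymethyl)-4,4,10-trimethyl-trans-octal-6-en-9α-yl]pent-2-enoic acid | CC(=O)OC/C(=C/C(=O)O)CC[C@@H]1[C@@H](CO)C=C[C@@H]2C(C)(C)CCC[C@@]12C | intermediate
32 | target | CC(=O)OC/C(=C/C(=O)O)CC[C@@H]1[C@@H](C=O)C=C[C@@H]2C(C)(C)CCC[C@@]12C | target

**Step count and risks**

Total step count: 21. Longest linear sequence: 17 (steps 1–8 and 13–21); steps 9–12 form the side-chain branch that joins in step 13.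

Steps most likely to fail:

1. Step 13. The radical chain may be short (slow, reversible addition of the tin radical to the ketone, reclosure or ring enlargement of the opened radical), and the tin enolate may lose its regio-integrity or add formaldehyde more than once. Fallback: starting from 12, the cyclopropane is opened with iodotrimethylsilane (CH2Cl2, −40 °C) to the 11-iodo trimethylsilyl enol ether F1. Lanthanide-triflate-catalysed hydroxymethylation with aqueous formaldehyde (Mukaiyama aldol) gives the iodo hydroxy ketone F2, and silylation (TBSCl, imidazole) gives the iodo silyl ether F3. Keck allylation of this primary iodide with 19 (AIBN, benzene, 80 °C) then leads to 23, where the route is rejoined.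

2. Step 2. Conversion may be low or facial selectivity poor in the conjugate addition of the hindered ketimine (slow imine–enamine tautomerisation next to a quaternary carbon). Fallback: starting from 1, enolisation (LiHMDS) and O-acylation with allyl chloroformate give the allyl enol carbonate F4. Pd-catalysed decarboxylative asymmetric allylic alkylation with a (S)-tert-butyl-phosphinooxazoline ligand gives the (S)-allyl ketone F5. Hydroboration–oxidation (9-BBN, then NaBO3) gives the primary alcohol F6, Dess–Martin oxidation the aldehyde F7, and addition of MeMgBr at −78 °C (the ring ketone is too hindered to react) the secondary alcohol F8. A second Dess–Martin oxidation returns to 6.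

3. Step 16. Regiocontrol may be lost in the dehydration (ionisation at C7 leading to the 7-ene or to rearranged products, or slow reaction of the hindered axial alcohol). Fallback: starting from 23, kinetic deprotonation at C6 (KHMDS, THF, −78 °C, one equivalent, to spare the side-chain ester) in the presence of N-(5-chloro-2-pyridyl)triflimide gives the Δ6 enol triflate F9. Pd-catalysed formate reduction (Pd(OAc)2, PPh3, Bu3N, HCO2H, DMF, 60 °C) leads to 25, so steps 15 and 16 are bypassed.

Further compounds

F1 | step 13 | 11-iodo trimethylsilyl enol ether (C7–OTMS, C7=C8) from ring opening of 12 | IC[C@@H]1C=C(O[Si](C)(C)C)C[C@@H]2C(C)(C)CCC[C@@]12C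
F2 | step 13 | 9α-(iodomethyl)-8β-(hydroxymethyl)-4,4,10-trimethyl-trans-decalin-7-one | IC[C@@H]1[C@@H](CO)C(=O)C[C@@H]2C(C)(C)CCC[C@@]12C
F3 | step 13 | TBS ether of F2 | IC[C@@H]1[C@@H](CO[Si](C)(C)C(C)(C)C)C(=O)C[C@@H]2C(C)(C)CCC[C@@]12C
F4 | step 2 | allyl 2,6,6-trimethylcyclohex-1-en-1-yl carbonate | C=CCOC(=O)OC1=C(C)CCCC1(C)C
F5 | step 2 | (S)-2-allyl-2,6,6-trimethylcyclohexanone | C=CC[C@]1(C)CCCC(C)(C)C1=O
F6 | step 2 | (S)-2-(3-hydroxypropyl)-2,6,6-trimethylcyclohexanone | OCCC[C@]1(C)CCCC(C)(C)C1=O
F7 | step 2 | (S)-3-(1,3,3-trimethyl-2-oxocyclohexyl)propanal | O=CCC[C@]1(C)CCCC(C)(C)C1=O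
F8 | step 2 | (S)-2-(3-hydroxybutyl)-2,6,6-trimethylcyclohexanone (carbinol epimers) | CC(O)CC[C@]1(C)CCCC(C)(C)C1=O
F9 | step 16 | Δ6 enol triflate of 23 (C7–OTf, C6=C7) | C=C(CC(=O)OCC[Si](C)(C)C)CC[C@@H]1[C@@H](CO[Si](C)(C)C(C)(C)C)C(OS(=O)(=O)C(F)(F)F)=C[C@@H]2C(C)(C)CCC[C@@]12C
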